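**Plan** (cyclopenta[c]pyran numbering: C1 bears the coumarin, O2, C3 acyl, C4 methyl, C4a, C5, C6, C7 methyl, C7a)
Retrosynthesis: cut C1–C3' (C1 acetal + 4-hydroxy-5-methylcoumarin), then C3–acyl (C3 vinyl anion + Weinreb amide of (R)-2-hydroxy-3-methylbutanoic acid), open the dihydropyran to the 1,5-dialdehyde/1,5-diol, and last cut C7a–C7 of the cyclopentane.
Enabling feature: C7a carries the one-carbon unit C1 and lies between methyl-bearing C7 and C4a, which bears the three-carbon unit C4(Me)=C3. With C1 put back between C7a and C7, the cyclopentane is the cyclohexanone ring of trans-dihydrocarvone (isopropenyl = C4, C4-Me, C3), so a Wolff ring contraction of its α-diazo ketone makes the C7a–C7 bond.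
Forward: (S)-carvone → dihydrocarvone → diazo ketone → photochemical ring contraction (cyclopentane) → diol → iridodial → cis-fused dihydropyran lactol, then acetal → C3 acylation → C1 arylation → desilylation.
Stereochemistry: C4a is C5 of (S)-carvone; C7 is the trans C2 methyl centre of dihydrocarvone, kept in the 1,2-shift; C7a is set by thermodynamic ring–chain equilibration to the cis-fused bicycle; C1 by convex-face attack on the oxocarbenium ion; the carbinol carbon comes from the chiral-pool hydroxy acid.

Key step: step 3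

Remark: acid 6, diol 7 and acetal 10 are carried as epimer mixtures at centres (C7a, C4, C1) that are equilibrated or destroyed later; 4-hydroxy-5-methylcoumarin is made in one step because its commercial supply is uncertain.

Step 1
Reactants: 1 (S)-(+)-carvone
Product: 2 (2S,5S)-2-methyl-5-(prop-1-en-2-yl)cyclohexan-1-one (trans-dihydrocarvone)
Conditions: L-Selectride, THF, –78 °C; MeOH/H2O quench, then cat. NaOMe, MeOH, rt
Reagents that add atoms: none
Why: Conjugate hydride reduction of the β-unsubstituted enone gives the enolate, and protonation under equilibrating conditions should leave the C2 methyl equatorial and trans to the isopropenyl group, the carvone C5 centre being untouched.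

Step 2
Reactants: 2 (2S,5S)-2-methyl-5-(prop-1-en-2-yl)cyclohexan-1-one
Product: 4 (3R,6S)-2-diazo-6-methyl-3-(prop-1-en-2-yl)cyclohexan-1-one, via trifluoroacetyl diketone 3 (not isolated)
Conditions: LiHMDS, THF, –78 °C; CF3CO2CH2CF3; aq. HCl work-up; then 4-acetamidobenzenesulfonyl azide, Et3N, H2O, MeCN, rt
Reagents that add atoms: 4-acetamidobenzenesulfonyl azide, CC(=O)Nc1ccc(cc1)S(=O)(=O)N=[N+]=[N-]; 2,2,2-trifluoroethyl trifluoroacetate, O=C(OCC(F)(F)F)C(F)(F)F (its CF3CO group is carried only in 3)
Why: Detrifluoroacetylative diazo transfer: the kinetic enolate forms at the methylene α-carbon (the only α-position able to carry a diazo group), is C-trifluoroacylated, and diketone 3 takes up N2 from the sulfonyl azide with loss of the trifluoroacetyl group, the α'-methyl centre not being enolised.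

Step 3
Reactants: 4 (3R,6S)-2-diazo-6-methyl-3-(prop-1-en-2-yl)cyclohexan-1-one
Product: 6 (2S,5S)-2-methyl-5-(prop-1-en-2-yl)cyclopentane-1-carboxylic acid (C1 epimers), via ketene 5 (not isolated)
Conditions: hν (365 nm LEDs or medium-pressure Hg lamp through Pyrex), THF/H2O 4:1, rt, N2
Reagents that add atoms: water, O
Why: Irradiation expels N2 from the s-Z-locked cyclic α-diazo ketone and the ring bond from the carbonyl carbon to the methyl-bearing carbon shifts to the diazo carbon, so that future C7 bonds to future C7a and the carbonyl carbon is extruded as the ketene carbon (future C1), which water converts into the acid. The closest known reaction type is the photochemical Wolff ring contraction of 2-diazocycloalkanones to cycloalkanecarboxylic acids. The cyclopentane is closed by a 1,2-alkyl shift (six- to five-membered ring contraction), not by an exo or endo cyclisation of a chain. C7 is the migrating carbon and keeps its configuration, so the trans methyl/isopropenyl relation of dihydrocarvone becomes the trans C7/C4a relation of the target; C4a is untouched, and C7a forms without control on protonation of the ketene hydrate and is corrected in step 5. The step needs the shift to win over 1,2-hydride migration from the adjacent C–H (enone formation) and over carbene capture by the isopropenyl group; the enforced s-Z geometry favours the concerted shift, and the neighbouring alkene could reach the carbene carbon only by forming a bicyclobutane.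

Step 4
Reactants: 6 (2S,5S)-2-methyl-5-(prop-1-en-2-yl)cyclopentane-1-carboxylic acid
Product: 7 2-[(1R,3S)-2-(hydroxymethyl)-3-methylcyclopentyl]propan-1-ol (epimers at ring C2 and at the side-chain CH)
Conditions: BH3·THF (excess), THF, 0 °C → rt; then 3 M NaOH, 30% H2O2, 0 °C → rt
Reagents that add atoms: hydrogen peroxide, OO
Why: Borane reduces the carboxylic acid to the primary alcohol and hydroborates the 1,1-disubstituted alkene anti-Markovnikov in the same pot, oxidative work-up giving the 1,5-diol; the new centre at C4 forms without control and is erased in step 5.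

Step 5
Reactants: 7 2-[(1R,3S)-2-(hydroxymethyl)-3-methylcyclopentyl]propan-1-ol
Product: 9 (1R,4aS,7S,7aR)-4,7-dimethyl-1,4a,5,6,7,7a-hexahydrocyclopenta[c]pyran-1-ol (nepetalactol), via iridodial 8 (not isolated)
Conditions: (COCl)2, DMSO, CH2Cl2, –78 °C; Et3N, –78 °C → rt; then DBU (0.2 equiv), rt
Reagents that add atoms: none
Why: Swern oxidation gives the dialdehyde, and base-mediated enolisation of both α-formyl centres (C7a, C4) together with ring–chain tautomerism should drain it into the cis-fused enol-lactol with the C7 methyl on the convex face, the preferred hemiacetal, so that C7a is set relative to the fixed C4a and C7 centres.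

Step 6
Reactants: 9 nepetalactol
Product: 10 (4aS,7S,7aR)-1-methoxy-4,7-dimethyl-1,4a,5,6,7,7a-hexahydrocyclopenta[c]pyran (anomer mixture)
Conditions: Ag2O, MeI, 4 Å MS, CH2Cl2, rt, dark
Reagents that add atoms: iodomethane, CI
Why: Purdie-type O-methylation of the anomeric hydroxyl under non-acidic conditions caps the lactol as a base-stable acetal without adding methanol across the acid-labile enol ether.

Step 7
Reactants: 11 (R)-2-hydroxy-3-methylbutanoic acid
Product: 12 (R)-2-hydroxy-N-methoxy-N,3-dimethylbutanamide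
Conditions: MeNHOMe·HCl, EDC·HCl, HOBt (cat.), N-methylmorpholine, CH2Cl2, 0 °C → rt
Reagents that add atoms: N,O-dimethylhydroxylamine hydrochloride, Cl.CNOC
Why: Carbodiimide-mediated amidation of the α-hydroxy acid gives the Weinreb amide without touching the stereocentre.

Step 8
Reactants: 12 (R)-2-hydroxy-N-methoxy-N,3-dimethylbutanamide
Product: 13 (R)-2-[(tert-butyldimethylsilyl)oxy]-N-methoxy-N,3-dimethylbutanamide
Conditions: TBSCl, imidazole, DMF, rt
Reagents that add atoms: tert-butyldimethylsilyl chloride, CC(C)(C)[Si](C)(C)Cl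
Why: Standard silylation of the secondary alcohol protects it against the organolithium of step 9.

Step 9
Reactants: 10 (4aS,7S,7aR)-1-methoxy-4,7-dimethyl-1,4a,5,6,7,7a-hexahydrocyclopenta[c]pyran; 13 (R)-2-[(tert-butyldimethylsilyl)oxy]-N-methoxy-N,3-dimethylbutanamide
Product: 15 (2R)-2-[(tert-butyldimethylsilyl)oxy]-1-[(4aS,7S,7aR)-1-methoxy-4,7-dimethyl-1,4a,5,6,7,7a-hexahydrocyclopenta[c]pyran-3-yl]-3-methylbutan-1-one, via C3-vinyllithium 14 (not isolated)
Conditions: t-BuLi (1.2 equiv), THF, –78 → 0 °C; recool to –78 °C, add 13, → 0 °C; H2O quench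
Reagents that add atoms: none
Why: Oxygen-directed vinylic deprotonation of the cyclic enol ether at C3 (the only sp2 C–H α to oxygen) gives the α-alkoxyvinyllithium, whose addition to the Weinreb amide stops at the chelated tetrahedral intermediate and releases the α-alkoxy enone on work-up (Weinreb ketone synthesis), with no new stereocentre.

Step 10
Reactants: 16 1-(2-hydroxy-6-methylphenyl)ethan-1-one
Product: 17 4-hydroxy-5-methyl-2H-chromen-2-one
Conditions: NaH (3 equiv), (EtO)2CO, toluene, 110 °C; then aq. HCl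
Reagents that add atoms: diethyl carbonate, CCOC(=O)OCC
Why: Claisen-type C-acylation of the ketone enolate by the carbonate and lactonisation onto the phenoxide give the 4-hydroxycoumarin.

Step 11
Reactants: 15 ketone acetal from step 9; 17 4-hydroxy-5-methyl-2H-chromen-2-one
Product: 18 3-[(1R,4aS,7S,7aR)-3-[(2R)-2-[(tert-butyldimethylsilyl)oxy]-3-methylbutanoyl]-4,7-dimethyl-1,4a,5,6,7,7a-hexahydrocyclopenta[c]pyran-1-yl]-4-hydroxy-5-methyl-2H-chromen-2-one
Conditions: Sc(OTf)3 (10 mol %), 4 Å MS, MeCN, 0 °C → rt
Reagents that add atoms: none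
Why: The Lewis acid ionises the methyl acetal to the C1 oxocarbenium ion, which is captured by the nucleophilic C3 of the 4-hydroxycoumarin (Friedel–Crafts-type C-glycosylation) on the convex face of the cis-fused bicycle, anti to the C7a–C7 bond, which should set C1 as R, any O-linked adduct reverting under the acid to the C-linked product.

Step 12
Reactants: 18 silyl ether from step 11
Product: 19 4-hydroxy-3-[(1R,4aS,7S,7aR)-3-[(2R)-2-hydroxy-3-methylbutanoyl]-4,7-dimethyl-1,4a,5,6,7,7a-hexahydrocyclopenta[c]pyran-1-yl]-5-methyl-2H-chromen-2-one (CNP0214255.1)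
Conditions: HF·pyridine, THF, 0 °C → rt
Reagents that add atoms: none
Why: Fluoride cleaves the Si–O bond under buffered conditions that should leave the enol ether, the α-hydroxy ketone centre and the coumarin untouched.

**Compound list**
1 | (S)-(+)-carvone, (5S)-2-methyl-5-(prop-1-en-2-yl)cyclohex-2-en-1-one | O=C1C[C@@H](C(C)=C)CC=C1C | starting material
2 | (2S,5S)-2-methyl-5-(prop-1-en-2-yl)cyclohexan-1-one | O=C1C[C@@H](C(C)=C)CC[C@@H]1C | intermediate
3 | (3S,6S)-6-methyl-3-(prop-1-en-2-yl)-2-(2,2,2-trifluoroacetyl)cyclohexan-1-one (C2 unspecified, enolised) | O=C1C(C(=O)C(F)(F)F)[C@@H](C(C)=C)CC[C@@H]1C | intermediate (not isolated)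
4 | (3R,6S)-2-diazo-6-methyl-3-(prop-1-en-2-yl)cyclohexan-1-one | O=C1C(=[N+]=[N-])[C@@H](C(C)=C)CC[C@@H]1C | intermediate
5 | [(2S,5R)-2-methyl-5-(prop-1-en-2-yl)cyclopentylidene]methanone (ketene) | O=C=C1[C@@H](C(C)=C)CC[C@@H]1C | intermediate (not isolated)
6 | (2S,5S)-2-methyl-5-(prop-1-en-2-yl)cyclopentane-1-carboxylic acid (C1 epimers) | OC(=O)C1[C@@H](C(C)=C)CC[C@@H]1C | intermediate
7 | 2-[(1R,3S)-2-(hydroxymethyl)-3-methylcyclopentyl]propan-1-ol (epimer mixture) | OCC1[C@@H](C(C)CO)CC[C@@H]1C | intermediate
8 | 2-[(1R,3S)-2-formyl-3-methylcyclopentyl]propanal (iridodial, epimer mixture) | O=CC1[C@@H](C(C)C=O)CC[C@@H]1C | intermediate (not isolated)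
9 | (1R,4aS,7S,7aR)-4,7-dimethyl-1,4a,5,6,7,7a-hexahydrocyclopenta[c]pyran-1-ol | CC1=CO[C@@H](O)[C@H]2[C@@H]1CC[C@@H]2C | intermediate
10 | (4aS,7S,7aR)-1-methoxy-4,7-dimethyl-1,4a,5,6,7,7a-hexahydrocyclopenta[c]pyran (anomers) | CC1=COC(OC)[C@H]2[C@@H]1CC[C@@H]2C | intermediate
11 | (R)-2-hydroxy-3-methylbutanoic acid | CC(C)[C@@H](O)C(=O)O | starting material
12 | (R)-2-hydroxy-N-methoxy-N,3-dimethylbutanamide | CC(C)[C@@H](O)C(=O)N(C)OC | intermediate
13 | (R)-2-[(tert-butyldimethylsilyl)oxy]-N-methoxy-N,3-dimethylbutanamide | CC(C)[C@@H](O[Si](C)(C)C(C)(C)C)C(=O)N(C)OC | intermediate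
14 | [(4aS,7S,7aR)-1-methoxy-4,7-dimethyl-1,4a,5,6,7,7a-hexahydrocyclopenta[c]pyran-3-yl]lithium | CC1=C([Li])OC(OC)[C@H]2[C@@H]1CC[C@@H]2C | intermediate (not isolated)
15 | (2R)-2-[(tert-butyldimethylsilyl)oxy]-1-[(4aS,7S,7aR)-1-methoxy-4,7-dimethyl-1,4a,5,6,7,7a-hexahydrocyclopenta[c]pyran-3-yl]-3-methylbutan-1-one | CC1=C(C(=O)[C@H](O[Si](C)(C)C(C)(C)C)C(C)C)OC(OC)[C@H]2[C@@H]1CC[C@@H]2C | intermediate
16 | 1-(2-hydroxy-6-methylphenyl)ethan-1-one | CC(=O)c1c(C)cccc1O | starting material
17 | 4-hydroxy-5-methyl-2H-chromen-2-one | Cc1cccc2oc(=O)cc(O)c12 | intermediate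
18 | 3-[(1R,4aS,7S,7aR)-3-[(2R)-2-[(tert-butyldimethylsilyl)oxy]-3-methylbutanoyl]-4,7-dimethyl-1,4a,5,6,7,7a-hexahydrocyclopenta[c]pyran-1-yl]-4-hydroxy-5-methyl-2H-chromen-2-one | CC1=C(C(=O)[C@H](O[Si](C)(C)C(C)(C)C)C(C)C)O[C@@H](c2c(O)c3c(C)cccc3oc2=O)[C@H]2[C@@H]1CC[C@@H]2C | intermediate
19 | 4-hydroxy-3-[(1R,4aS,7S,7aR)-3-[(2R)-2-hydroxy-3-methylbutanoyl]-4,7-dimethyl-1,4a,5,6,7,7a-hexahydrocyclopenta[c]pyran-1-yl]-5-methyl-2H-chromen-2-one | CC1=C(C(=O)[C@H](O)C(C)C)O[C@@H](c2c(O)c3c(C)cccc3oc2=O)[C@H]2[C@@H]1CC[C@@H]2C | target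

**Totals**
Total step count: 12. Longest linear sequence: 9 steps (steps 1–6, 9, 11, 12).

**Steps most likely to fail**

Step 9. Vinylic deprotonation at C3 of the β-methyl-substituted enol ether may be slow, so that allylic metalation (C4 methyl, C4a–H) or loss of methoxide competes. The hindered α-silyloxy Weinreb amide may also be enolised instead of attacked. The fallback sets out from 10 and comes back at 15. It makes the C3–metal bond from a lactone instead of by C–H deprotonation. PCC in CH2Cl2 should oxidise the enol ether to (4aS,7S,7aR)-1-methoxy-4,7-dimethylhexahydrocyclopenta[c]pyran-3(1H)-one F1. KHMDS and (PhO)2P(O)Cl in THF at –78 °C should convert this into the ketene acetal phosphate F2. Pd(PPh3)4, Me3SnSnMe3 and LiCl in THF at reflux should then give the vinylstannane F3. Tin–lithium exchange with MeLi at –78 °C gives vinyllithium 14 regiospecifically, and addition of 13 as in step 9 gives 15.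

Step 11. Ionisation at C1 may be slow because the 3-acyl group lowers the donor ability of the ring oxygen. O-alkylation of the coumarin, elimination toward a pyran diene, partial desilylation or poor facial selectivity at C1 may then take over. The fallback sets out from 15 and comes back at 18. It replaces acetal ionisation by a condensation on the open-chain aldehyde. PPTS in acetone/H2O should hydrolyse the acetal to the lactol F4. Its aldehyde tautomer should undergo Knoevenagel condensation with 17 (ethylenediammonium diacetate, CH2Cl2/EtOH, rt) to the alkylidene-chromanedione F5. F5 is not isolated: it should reclose by 6-endo oxa-Michael addition of the diketone enol oxygen to C1 under thermodynamic control and give 18.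

Step 5. Epimerisation at C7a may stay incomplete, leaving open-chain or trans-fused material, and the dialdehyde may oligomerise by aldol reaction under base. The fallback sets out from 6 and comes back at 9. It fixes C7a at the enol-lactone stage, where the centre is α to a lactone carbonyl. 9-BBN followed by NaOH/H2O2 should give the hydroxy acid F6. Dess–Martin periodinane should give the formyl acid (nepetalic acid) F7. Cyclodehydration (TsOH, toluene, reflux) followed by DBU equilibration should give cis-fused (4aS,7S,7aR)-nepetalactone F8. DIBAL-H in CH2Cl2 at –78 °C then gives lactol 9.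

Further compounds
F1 | step 9 | (4aS,7S,7aR)-1-methoxy-4,7-dimethylhexahydrocyclopenta[c]pyran-3(1H)-one | CC1C(=O)OC(OC)[C@H]2[C@@H]1CC[C@@H]2C
F2 | step 9 | diphenyl (4aS,7S,7aR)-1-methoxy-4,7-dimethyl-1,4a,5,6,7,7a-hexahydrocyclopenta[c]pyran-3-yl phosphate | CC1=C(OP(=O)(Oc3ccccc3)Oc3ccccc3)OC(OC)[C@H]2[C@@H]1CC[C@@H]2C
F3 | step 9 | trimethyl[(4aS,7S,7aR)-1-methoxy-4,7-dimethyl-1,4a,5,6,7,7a-hexahydrocyclopenta[c]pyran-3-yl]stannane | CC1=C([Sn](C)(C)C)OC(OC)[C@H]2[C@@H]1CC[C@@H]2C
F4 | step 11 | (2R)-2-[(tert-butyldimethylsilyl)oxy]-1-[(4aS,7S,7aR)-1-hydroxy-4,7-dimethyl-1,4a,5,6,7,7a-hexahydrocyclopenta[c]pyran-3-yl]-3-methylbutan-1-one | CC1=C(C(=O)[C@H](O[Si](C)(C)C(C)(C)C)C(C)C)OC(O)[C@H]2[C@@H]1CC[C@@H]2C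
F5 | step 11 | 3-{[(1R,2S,5S)-2-[(5R)-5-[(tert-butyldimethylsilyl)oxy]-6-methyl-3,4-dioxoheptan-2-yl]-5-methylcyclopentyl]methylidene}-5-methylchromane-2,4-dione | Cc1cccc2OC(=O)C(=C[C@@H]3[C@@H](C)CC[C@@H]3C(C)C(=O)C(=O)[C@H](O[Si](C)(C)C(C)(C)C)C(C)C)C(=O)c12
F6 | step 5 | (2S,5R)-5-(1-hydroxypropan-2-yl)-2-methylcyclopentane-1-carboxylic acid | OC(=O)C1[C@@H](C(C)CO)CC[C@@H]1C
F7 | step 5 | (2S,5R)-2-methyl-5-(1-oxopropan-2-yl)cyclopentane-1-carboxylic acid | OC(=O)C1[C@@H](C(C)C=O)CC[C@@H]1C
F8 | step 5 | (4aS,7S,7aR)-4,7-dimethyl-5,6,7,7a-tetrahydrocyclopenta[c]pyran-1(4aH)-one | CC1=COC(=O)[C@H]2[C@@H]1CC[C@@H]2C
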